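**Retrosynthetic overview**

- Feature: C4 and C6 of the benzo ring are both meta to N1 and ortho/para to C3a. In N-protonated indoline (1) the ammonium group at N1 and the C3 methylene arm on C3a therefore point to exactly these two carbons, which substitution of indole itself cannot reach.
- Key disconnection: the C6–Br and C4–Br bonds, made from 1 and bromine (2) in sulfuric acid, through 6-bromoindoline (3) to 4,6-dibromoindoline (4).
- Late aromatization: the C2–C3 double bond of 4,6-dibromoindole (5) is introduced only after the arene brominations, by dehydrogenation of 4.
- Last disconnection: C3–Br, from 5 and N-bromosuccinimide (6), giving 3,4,6-tribromoindole (7).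
- Rings: none is formed; the benzo ring and the five-membered nitrogen ring both come with 1.

Key step: step 1

Remark: in concentrated sulfuric acid the indolines are present as N-protonated hydrogensulfate salts; they are numbered and drawn as the free bases released on basic work-up.

**Route**

Step 1
Reactants: 1 indoline; 2 bromine
Product: 4 4,6-dibromoindoline, via 6-bromoindoline 3 (not isolated)
Conditions: Br2 (2.1 equiv), Ag2SO4 (1.1 equiv), conc. H2SO4, 0 °C to rt; ice, filter AgBr, aq NaOH
Reagents that add atoms: bromine, BrBr
Why: Electrophilic aromatic substitution of the Derbyshire–Waters type, in which Ag2SO4 removes bromide from Br2 as AgBr and leaves a Br+ equivalent, acts on the indolinium ion, the only form of 1 present in concentrated H2SO4, so the ring reacts as a deactivated arene and not as an aniline. The closest known reaction type is the C6-selective bromination and nitration of indoline in sulfuric acid; the second substitution is the same reaction applied to the protonated form of 3. No ring is closed and no stereocenter is formed. The first bromine should enter at C6, para to the methylene arm on C3a and meta to N1, because the σ-complexes from attack at C5 or C7 place positive charge on C7a next to the ammonium nitrogen. The second bromination must choose C4 over C5 and C7: C4 is ortho to the alkyl arm and again meta to N1, whereas the ortho pull of the C6 bromine toward C5 and C7 is opposed by the para and ortho ammonium group, and C7 is also flanked by two substituents. A third bromination should be held back by the stoichiometry of two Br+ per indoline and by the combined deactivation from two bromines and the ammonium group.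

Step 2
Reactants: 4 4,6-dibromoindoline
Product: 5 4,6-dibromoindole
Conditions: DDQ (1.1 equiv), 1,4-dioxane, rt
Reagents that add atoms: none
Why: Quinone dehydrogenation, in which hydride is abstracted from C2 next to nitrogen and a proton is then lost from C3, should aromatize the five-membered ring while leaving both aryl C–Br bonds untouched, since no hydrogenolysis-active metal is present.

Step 3
Reactants: 5 4,6-dibromoindole; 6 N-bromosuccinimide
Product: 7 3,4,6-tribromoindole
Conditions: NBS (1.0 equiv), DMF, 0 °C, dark; aq Na2S2O3
Reagents that add atoms: N-bromosuccinimide, O=C1CCC(=O)N1Br
Why: Electrophilic bromination of an indole at C3, its most nucleophilic (enamine-like) carbon, should be clean because the two bromines deactivate the benzo ring, and one equivalent at 0 °C limits a second bromination at C2.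

**Compound list**

1 | indoline (2,3-dihydro-1H-indole) | C1Cc2ccccc2N1 | starting material
2 | bromine | BrBr | starting material
3 | 6-bromoindoline (N-protonated in the flask) | Brc1ccc2CCNc2c1 | intermediate
4 | 4,6-dibromoindoline | Brc1cc(Br)c2CCNc2c1 | intermediate
5 | 4,6-dibromoindole | Brc1cc(Br)c2cc[nH]c2c1 | intermediate
6 | N-bromosuccinimide | O=C1CCC(=O)N1Br | starting material
7 | 3,4,6-tribromoindole | Brc1cc(Br)c2c(Br)c[nH]c2c1 | target

**Step count and risks**

Total step count: 3. Longest linear sequence: 3 steps (1 → 4 → 5 → 7).

Steps most likely to fail, in order of risk:

1. Step 1. The risk is loss of site control in the second bromination: attack at C5, ortho to the first bromine, would compete with attack at C4, and imperfect stopping at the dibromide would add mono- and tribromides that are hard to separate. The fallback sets out from 1 and returns at 4. It uses a nitro group as a placeholder for the C6 bromine, so that all three substituents direct a single bromination to C4.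
   - Nitration of 1 (KNO3, conc. H2SO4, 0 °C) should give 6-nitroindoline F1.
   - Bromination of its indolinium ion (dibromoisocyanuric acid, conc. H2SO4, rt) should give 4-bromo-6-nitroindoline F2, since C4 is meta to both the nitro and the ammonium group and ortho to the alkyl arm.
   - N-Acetylation (Ac2O, pyridine) should give 1-acetyl-4-bromo-6-nitroindoline F3.
   - Reduction with Fe powder and NH4Cl in aqueous ethanol, which spares the C–Br bond, should give 1-acetyl-6-amino-4-bromoindoline F4.
   - Diazotization (NaNO2, aq HBr, 0 °C) should give 1-acetyl-4-bromoindoline-6-diazonium bromide F5, which under Sandmeyer conditions (CuBr, aq HBr, 60 °C) should give 1-acetyl-4,6-dibromoindoline F6.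
   - Acid hydrolysis of the amide (6 M HCl, ethanol, reflux; then aq NaOH) should return 4.

2. Step 3. The risk is a second bromination at C2, or acid- and light-promoted decomposition and oligomerization of the N–H 3-bromoindole during work-up and chromatography; the peri bromine at C4 may also slow attack at C3 and worsen both. The fallback sets out from 5 and returns at 7. It shields nitrogen and C2 with a silyl group.
   - Deprotonation and silylation (NaH, then tert-butyldimethylsilyl chloride, THF, 0 °C) should give 1-(tert-butyldimethylsilyl)-4,6-dibromoindole F7.
   - NBS in THF at −78 °C should give the stable, chromatographable 1-(tert-butyldimethylsilyl)-3,4,6-tribromoindole F8.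
   - Tetrabutylammonium fluoride in THF at 0 °C should remove the silyl group and give 7.

3. Step 2. The risk is incomplete hydride abstraction from the electron-poor indoline, or further oxidation and adduct formation between the quinone and the indole product. The fallback sets out from 4 and returns at 5. It replaces hydride abstraction by N-halogenation and elimination.
   - Trichloroisocyanuric acid (one third equiv, CH2Cl2, 0 °C) should give 4,6-dibromo-1-chloroindoline F9.
   - DBU should then eliminate hydrogen chloride to give 4,6-dibromo-3H-indole F10, which tautomerizes to 5.

**Further compounds**

F1 | step 1 | 6-nitroindoline | [O-][N+](=O)c1ccc2CCNc2c1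
F2 | step 1 | 4-bromo-6-nitroindoline | [O-][N+](=O)c1cc(Br)c2CCNc2c1
F3 | step 1 | 1-acetyl-4-bromo-6-nitroindoline | CC(=O)N1CCc2c(Br)cc(cc21)[N+](=O)[O-]
F4 | step 1 | 1-acetyl-6-amino-4-bromoindoline | CC(=O)N1CCc2c(Br)cc(N)cc21
F5 | step 1 | 1-acetyl-4-bromoindoline-6-diazonium bromide | CC(=O)N1CCc2c(Br)cc(cc21)[N+]#N.[Br-]
F6 | step 1 | 1-acetyl-4,6-dibromoindoline | CC(=O)N1CCc2c(Br)cc(Br)cc21
F7 | step 3 | 1-(tert-butyldimethylsilyl)-4,6-dibromoindole | CC(C)(C)[Si](C)(C)n1ccc2c(Br)cc(Br)cc21
F8 | step 3 | 1-(tert-butyldimethylsilyl)-3,4,6-tribromoindole | CC(C)(C)[Si](C)(C)n1cc(Br)c2c(Br)cc(Br)cc21
F9 | step 2 | 4,6-dibromo-1-chloroindoline | ClN1CCc2c(Br)cc(Br)cc21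
F10 | step 2 | 4,6-dibromo-3H-indole | Brc1cc(Br)c2CC=Nc2c1
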